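(The rate constants are assumed.)

Read the constants in pairs: at each fork a step that needs reagent stands against a step that does not.

    substrate → intermediate A (k1 = 0.00335 s⁻¹)
    intermediate A → intermediate B (k2 = 8.18 × 10⁻⁴ s⁻¹)
    reagent + intermediate A → intermediate C (k3 = 0.0355 L mol⁻¹ s⁻¹)
    reagent + intermediate B ⇌ intermediate D (K4 = 5.7 L mol⁻¹, k4 = 0.0380 L mol⁻¹ s⁻¹)
    intermediate C → target (k5 = 0.00233 s⁻¹)
    reagent + intermediate C → side product (k6 = 0.0877 L mol⁻¹ s⁻¹)

| flask | substrate | reagent | time |
|---|---|---|---|
| violet | 0.079 M | 0.100 M | 30 min |
| green | 0.079 M | 0.410 M | 30 min |
| amber | 0.079 M | 0.210 M | 30 min |

* which of these there is most of at the end, counted by the substrate in it, violet (intermediate A / side product / intermediate D / intermediate B / target)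
* which of these there is most of at the end, counted by the substrate in it, green (intermediate A / side product / intermediate D / intermediate B / target)
* which of these there is most of at the end, counted by the substrate in it, amber (intermediate A / side product / intermediate D / intermediate B / target)
* how much there is at the end of the one of these that leads, in percent of the substrate charged: violet
* how much there is at the end of the one of these that leads, in percent of the substrate charged: green
* how much there is at the end of the one of these that leads, in percent of the substrate charged: amber

Begin with the first step and count what is left, not what is made. Its half-life of 3.4 min is short beside the 30 min, so 0.241 % of the substrate stands at the end. Reagent plays no part in that step, so the open question is where the substrate goes.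

Now add the first fork. At a steady [reagent] the step to intermediate C is pseudo-first-order, and intermediate A splits by 8.18 × 10⁻⁴ s⁻¹ against 0.0355 L mol⁻¹ s⁻¹ times [reagent]. Define the fork level as the [reagent] at which a fork splits evenly: 0.0230 M for intermediate A, and for intermediate C, where 0.00233 s⁻¹ stands against 0.0877 L mol⁻¹ s⁻¹, 0.0266 M. The fraction that stays on the way to side product is [reagent] over [reagent] plus fork level. At amber's charge that leaves 90.1 % after the first fork. Add the second fork, multiply, and 80.0 % remains.

Then let the reagent be spent, at two per substrate on the way to side product. Amber's charge exceeds that need of 0.158 M, and so does green's, so take the mean level as charge minus 0.079 M: 0.131 M for amber and 0.331 M for green. The fractions left give 70.7 % for amber and 86.5 % for green.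

Violet's charge falls short of the need, so expect its reagent to fall far and take half the charge, 0.0500 M, as the mean level, which gives 44.7 %. But at that level violet's intermediate A leaves at 0.156 min⁻¹, slower than the 0.2 min⁻¹ of the step that makes it, and this reckoning keeps 3.09 % of the charge there at the end. Take that out and commit to 43.3 %.

Rank the routes by the same fractions, letting intermediate D take its slice of what leaks to intermediate B. At the head stand side product in violet, side product in green and side product in amber.

The forecast names side product, side product and side product, at 38 % for violet (33 % to 43 %), 86 % for green (83 % to 89 %) and 69 % for amber (64 % to 74 %). Its grounds: “Each substrate taken to side product uses two reagents, so reagent depletion matters.” My violet figure stands higher than its 38 %.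

The flask gives side product at 38.5 % in violet, side product at 86.2 % in green and side product at 70.6 % in amber. Amber ends with 0.0835 M of free reagent, above the fork level of 0.0266 M, while violet ends with 0.0177 M, below it. A flask like amber but charged with 0.052 M of reagent ends with 0.00586 M, also below that level, and there intermediate B leads at 42.9 % against 16.5 % of side product.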